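**Retrosynthetic overview**
1. Guidongnin ⇒ 15-oxo-16-ene 34 (reduction at C15, removal of the 11-O-silyl group). The strategy rests on the 2-methylidenecyclopentanol of ring D: carbinol C15 bonded to C16(=C17H2), the two-carbon bridge that spans C8 and C13 of ring C.
2. 34 ⇒ aldehyde 33: the C15–H of the C8 aldehyde is added across the C13 ethynyl group (C15–C16 bond, ring D closed last).
3. 33 ⇒ tricyclic lactone 30: C15 by aldol with formaldehyde at C8; ring C by samarium diiodide ketyl cyclisation (C9–C11) onto the C8=C9 unsaturated δ-lactone; C8–C14 by alkylation of spiro bis-lactone 14 with iodide 22 (C13 from asymmetric conjugate alkynylation).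
4. 14 ⇒ epoxide 11 + acrylate 12 (titanocene radical coupling: C9–C10 and the spiro δ-lactone); the γ-lactone on ring A by intramolecular C-acylation of ketone 7; C4 by copper-catalysed conjugate addition to 3-methylcyclohex-2-en-1-one.
5. Ring order: A (carbocycle of the starting enone) → γ-lactone → δ-lactone → C → D.

Key step: step 22

Remark: ent-kaurane numbering is used (ring A C1–C5/C10, δ-lactone C7–O–C20, ring C C8/C9/C11–C14, ring D C8/C14/C13/C16/C15); where C8 or C11 is epimerisable or re-set in a later step it is left undefined in the SMILES.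

**Fragment 1: spiro bis-lactone 14**

Step 1
Reactants: 1 3-methylcyclohex-2-en-1-one; 2 trimethylsilylacetylene
Product: 4 (R)-3-methyl-3-[1-(trimethylsilyl)ethenyl]cyclohexan-1-one, via diisobutyl[1-(trimethylsilyl)ethenyl]alane 3 (not isolated)
Conditions: 2, i-Bu2AlH, hexanes/THF, 55 °C; then 1, CuCl2·2H2O (5 mol %), chiral sulfonate-bearing imidazolinium salt (NHC ligand precursor, enantiomer giving the R ketone), THF, −78 → −15 °C
Reagents that add atoms: none
Why: Hydroalumination places aluminium on the silicon-bearing carbon, and the NHC–copper catalysed enantioselective conjugate addition of this vinylalane to the β-substituted enone should create the C4 quaternary centre, its configuration fixed by the ligand.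

Step 2
Reactants: 4 (R)-3-methyl-3-[1-(trimethylsilyl)ethenyl]cyclohexan-1-one
Product: 5 (R)-3-ethenyl-3-methylcyclohexan-1-one
Conditions: CF3CO2H, CH2Cl2, 0 °C → rt
Reagents that add atoms: none
Why: Ipso-protodesilylation of the vinylsilane (β-silyl cation) should leave the plain vinyl group without touching the quaternary centre.

Step 3
Reactants: 5 (R)-3-ethenyl-3-methylcyclohexan-1-one
Product: 7 (R)-3-(hydroxymethyl)-3-methylcyclohexan-1-one, via keto aldehyde 6 (not isolated)
Conditions: O3, CH2Cl2/MeOH, −78 °C; Me2S; then NaBH(OAc)3, AcOH, rt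
Reagents that add atoms: ozone, [O-][O+]=O
Why: Ozonolysis cuts the vinyl group down to the C19 aldehyde, and NaBH(OAc)3 should reduce the aldehyde chemoselectively beside the ketone.

Step 4
Reactants: 7 (R)-3-(hydroxymethyl)-3-methylcyclohexan-1-one
Product: 9 (3aR,7aR)-3a-methylhexahydro-2-benzofuran-1,7-dione, via imidazole-1-carboxylate 8 (not isolated)
Conditions: CDI, CH2Cl2, rt; then NaH, THF, 0 °C → reflux; aq. HCl
Reagents that add atoms: 1,1'-carbonyldiimidazole, O=C(n1ccnc1)n1ccnc1
Why: Dieckmann-type intramolecular C-acylation of the equilibrating ketone enolate: only the C5 enolate can reach the tethered acyl imidazole, the five-membered lactone can only form cis-fused (setting C5), and the β-keto lactone is drained as its stabilised enolate.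

Step 5
Reactants: 9 (3aR,7aR)-3a-methylhexahydro-2-benzofuran-1,7-dione
Product: 10 (3aR,7aS)-3a-methyl-7-methylidenehexahydro-2-benzofuran-1(3H)-one
Conditions: Zn, CH2Br2, TiCl4, THF/CH2Cl2, 0 °C → rt
Reagents that add atoms: dibromomethane, BrCBr
Why: Takai–Lombardo methylenation, whose non-basic zinc/titanium methylene reagent attacks ketones but not lactones and should leave the cis-fused C5 centre in place.

Step 6
Reactants: 10 (3aR,7aS)-3a-methyl-7-methylidenehexahydro-2-benzofuran-1(3H)-one
Product: 11 C10,C20-epoxide of 10 (spiro-oxirane; both C10 epimers)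
Conditions: mCPBA, NaHCO3, CH2Cl2, 0 °C
Reagents that add atoms: mCPBA, O=C(OO)c1cccc(Cl)c1
Why: Prilezhaev epoxidation of the 1,1-disubstituted alkene; the C10 configuration does not matter because C10 becomes a radical in the next step.

Step 7
Reactants: 11 C10,C20-epoxide of 10; 12 2,2,2-trifluoroethyl acrylate
Product: 14 spiro bis-lactone (ring A with cis-fused 6,19-γ-lactone; 7,20-δ-lactone spiro at C10), via hydroxy trifluoroethyl ester 13 (not isolated)
Conditions: Cp2TiCl2 (30 mol %), Zn, 2,4,6-collidine·HCl, THF, rt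
Reagents that add atoms: none
Why: Trivalent titanium (Cp2TiCl) opens the epoxide to the tertiary C10 radical, which should add to the acrylate (Giese addition) on the convex face away from the axial C19 methylene of the lactone bridge, setting C10 with C9 trans to C6; the C20 alkoxide then lactonises onto the activated ester.

**Fragment 2: iodide 22**

Step 8
Reactants: 15 allyloxy-tert-butyldimethylsilane; 16 (E)-crotonaldehyde
Product: 17 (E)-4-(tert-butyldimethylsilyloxy)but-2-enal
Conditions: second-generation Hoveyda–Grubbs catalyst (2 mol %), 16 (3 equiv), CH2Cl2, 40 °C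
Reagents that add atoms: none
Why: Olefin cross-metathesis of a terminal allyl ether with an enal should give the E enal under thermodynamic control.

Step 9
Reactants: 17 (E)-4-(tert-butyldimethylsilyloxy)but-2-enal; 18 (triisopropylsilyl)acetylene
Product: 19 (S)-3-[(tert-butyldimethylsilyloxy)methyl]-5-(triisopropylsilyl)pent-4-ynal
Conditions: [Rh(OAc)(C2H4)2]2 (2.5 mol %), DTBM-SEGPHOS (enantiomer giving the 3S aldehyde), MeOH, 40 °C
Reagents that add atoms: none
Why: Rhodium-catalysed asymmetric conjugate alkynylation of an enal with a bulky silylacetylene; the bisphosphine enantiomer fixes the face of alkynyl transfer and so the future C13.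

Step 10
Reactants: 19 (S)-3-[(tert-butyldimethylsilyloxy)methyl]-5-(triisopropylsilyl)pent-4-ynal
Product: 20 (S)-tert-butyl{[2-(2,2-dimethoxyethyl)-4-(triisopropylsilyl)but-3-yn-1-yl]oxy}dimethylsilane
Conditions: HC(OMe)3, PPTS (cat.), MeOH, 0 °C
Reagents that add atoms: trimethyl orthoformate, COC(OC)OC; methanol, CO
Why: Acid-catalysed acetalisation masks the future C11 aldehyde for the enolate steps; the stereocentre is β to the carbonyl and cannot epimerise.

Step 11
Reactants: 20 (S)-tert-butyl{[2-(2,2-dimethoxyethyl)-4-(triisopropylsilyl)but-3-yn-1-yl]oxy}dimethylsilane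
Product: 21 (S)-2-(2,2-dimethoxyethyl)-4-(triisopropylsilyl)but-3-yn-1-ol
Conditions: TBAF, AcOH, THF, 0 °C
Reagents that add atoms: none
Why: Fluoride should cleave the primary O–Si bond much faster than the C(sp)–Si(i-Pr)3 bond, and the buffered, non-acidic medium keeps the acyclic acetal from closing onto the new hydroxyl.

Step 12
Reactants: 21 (S)-2-(2,2-dimethoxyethyl)-4-(triisopropylsilyl)but-3-yn-1-ol
Product: 22 (S)-[3-(iodomethyl)-5,5-dimethoxypent-1-yn-1-yl]tri(propan-2-yl)silane
Conditions: I2, PPh3, imidazole, CH2Cl2, 0 °C → rt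
Reagents that add atoms: iodine, II
Why: Appel-type (Garegg–Samuelsson) iodination of the primary alcohol under imidazole buffering, which spares the acetal.

**Union of the fragments and rings C and D**

Step 13
Reactants: 14 spiro bis-lactone; 22 (S)-[3-(iodomethyl)-5,5-dimethoxypent-1-yn-1-yl]tri(propan-2-yl)silane
Product: 23 C8-alkylated spiro bis-lactone (C8 epimers; side chain with C13 alkynylsilane and C11 dimethyl acetal)
Conditions: LiN(i-Pr)2, THF, −78 °C; then 22, DMPU, −78 → −20 °C
Reagents that add atoms: none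
Why: Kinetic enolisation should occur at the C8 methylene of the δ-lactone (C5–H of the γ-lactone lies between two quaternary carbons), and SN2 alkylation forms C8–C14; the C8 configuration is removed in the next step.

Step 14
Reactants: 23 C8-alkylated spiro bis-lactone
Product: 25 C8=C9 unsaturated δ-lactone carrying the C11 dimethyl acetal, via C8 phenylselenide 24 (not isolated)
Conditions: LiN(i-Pr)2, THF, −78 °C; PhSeBr; then H2O2, pyridine, CH2Cl2, 0 °C → rt
Reagents that add atoms: none
Why: α-Selenenylation followed by selenoxide syn-elimination, which in six-membered lactones is expected to go into the ring and give the endocyclic C8=C9 alkene.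

Step 15
Reactants: 25 C8=C9 unsaturated δ-lactone carrying the C11 dimethyl acetal
Product: 26 C8=C9 unsaturated δ-lactone C11 aldehyde
Conditions: TsOH·H2O (cat.), acetone/H2O, rt
Reagents that add atoms: water, O
Why: Acid-catalysed acetal hydrolysis frees the C11 aldehyde; the lactones and the silylalkyne should tolerate dilute acid.

Step 16
Reactants: 26 C8=C9 unsaturated δ-lactone C11 aldehyde
Product: 27 tricyclic C11 alcohol (ring C closed; C11 and C8 epimers)
Conditions: SmI2, LiBr, t-BuOH, THF, −78 °C
Reagents that add atoms: none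
Why: Samarium diiodide ketyl–olefin cyclisation (6-endo): the C11 ketyl should add to C9 on the face next to C1H2 and away from the branched C5, through a chair with the C13 alkynyl group equatorial, which sets C9; the alkoxide is expected equatorial (trans to C10), and both C11 and C8 are re-set later.

Step 17
Reactants: 27 tricyclic C11 alcohol
Product: 28 tricyclic C11 ketone (C8 epimers)
Conditions: Dess–Martin periodinane, NaHCO3, CH2Cl2, rt
Reagents that add atoms: none
Why: Buffered Dess–Martin oxidation erases the uncontrolled C11 configuration without epimerising C9.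

Step 18
Reactants: 28 tricyclic C11 ketone
Product: 30 11-O-TBS ether of the 11R alcohol (C8 epimers), via 11R alcohol 29 (not isolated)
Conditions: LiBH(s-Bu)3, THF, −78 °C; then TBSOTf, 2,6-lutidine, −78 → 0 °C
Reagents that add atoms: tert-butyldimethylsilyl triflate, CC(C)(C)[Si](C)(C)OS(=O)(=O)C(F)(F)F
Why: The bulky hydride should attack the ring C ketone equatorially (C10 equatorial), giving the axial 11-alkoxide cis to C10 (11R); silylation in the same flask keeps that alkoxide from translactonising onto C7.

Step 19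
Reactants: 30 11-O-TBS ether of the 11R alcohol
Product: 31 C8 hydroxymethyl tricycle (15-alcohol; 11-OTBS; silylalkyne)
Conditions: LiN(i-Pr)2, THF, −78 °C; CH2O (gas), −78 °C; AcOH
Reagents that add atoms: formaldehyde, C=O
Why: Aldol addition of the δ-lactone enolate to formaldehyde; attack anti to the axial C11 silyl ether should place C15 cis to H9 and to the C13 alkynyl group (8S), giving the cis-fused lactone.

Step 20
Reactants: 31 C8 hydroxymethyl tricycle
Product: 32 terminal alkyne 15-alcohol (11-OTBS)
Conditions: AgF, MeOH/THF, rt, dark; then 1 M HCl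
Reagents that add atoms: none
Why: Silver fluoride cleaves the C(sp)–Si bond through the silver acetylide, which dilute acid protonates, and should leave the hindered secondary O-silyl ether intact.

Step 21
Reactants: 32 terminal alkyne 15-alcohol
Product: 33 C8 aldehyde with C13 ethynyl group and 11-OTBS (key-step precursor)
Conditions: Dess–Martin periodinane, NaHCO3, CH2Cl2, 0 °C → rt
Reagents that add atoms: none
Why: Dess–Martin oxidation of the neopentyl primary alcohol; the aldehyde sits on the quaternary C8 and cannot enolise.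

Step 22
Reactants: 33 C8 aldehyde with C13 ethynyl group and 11-OTBS
Product: 34 15-oxo-16-ene tetracycle (11-OTBS)
Conditions: [Rh(dppe)]ClO4 (10 mol %, from [Rh(nbd)(dppe)]ClO4 and H2), acetone, 0.005 M, rt → 50 °C
Reagents that add atoms: none
Why: Proposed new method: cationic monovalent rhodium inserts into the formyl C–H bond of 33 to give an acyl rhodium hydride, the C13 ethynyl group coordinates, syn hydrometalation puts rhodium on C16 (six-membered rhodacycle) and C–C reductive elimination forms C15–C16; the closest known reaction is the cationic rhodium bisphosphine cyclisation of 5-alkynals bearing internal alkynes to 2-alkylidenecyclopentanones, extended here to a terminal alkyne and a bridged ring. Ring D closes in the 5-exo-dig mode across ring C and completes the bicyclo[3.2.1]octane. No stereocentre is formed; C8 and C13 already carry the aldehyde and the ethynyl group cis, so the chair with both groups axial can close. The step needs ring closure to outrun decarbonylation and alkyne oligomerisation: the aldehyde is non-enolisable, the other chair is penalised by a syn-axial contact between C7 and the 11-O-silyl group so the reactive chair is populated, and high dilution suppresses intermolecular alkyne coupling. Exo regiochemistry is secured because the endo mode would need a seven-membered rhodacycle and would give a bicyclo[2.2.2]octenone.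

Step 23
Reactants: 34 15-oxo-16-ene tetracycle (11-OTBS)
Product: 35 guidongnin 11-O-TBS ether
Conditions: NaBH4, CeCl3·7H2O, MeOH, −78 → −40 °C
Reagents that add atoms: none
Why: Luche 1,2-reduction of the exo-methylene enone; hydride should attack C15 from the exo face (the side of the C14 bridge), giving the endo alcohol syn to C9 (15R), and the lactones are not reduced at this temperature.

Step 24
Reactants: 35 guidongnin 11-O-TBS ether
Product: 36 guidongnin
Conditions: HF·pyridine, pyridine, THF, 0 °C → rt
Reagents that add atoms: none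
Why: Acidic fluoride desilylation avoids base at the β-hydroxy lactone (no retro-aldol), and in the rigid cage the equatorial 11-hydroxyl cannot reach C7.

**Compound list**
1 | 3-methylcyclohex-2-en-1-one | CC1=CC(=O)CCC1 | starting material
2 | trimethylsilylacetylene | C#C[Si](C)(C)C | starting material
3 | diisobutyl[1-(trimethylsilyl)ethenyl]alane | C=C([Si](C)(C)C)[Al](CC(C)C)CC(C)C | intermediate
4 | (R)-3-methyl-3-[1-(trimethylsilyl)ethenyl]cyclohexan-1-one | O=C1CCC[C@@](C)(C(=C)[Si](C)(C)C)C1 | intermediate
5 | (R)-3-ethenyl-3-methylcyclohexan-1-one | O=C1CCC[C@@](C)(C=C)C1 | intermediate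
6 | (R)-1-methyl-3-oxocyclohexane-1-carbaldehyde | O=C1CCC[C@@](C)(C=O)C1 | intermediate
7 | (R)-3-(hydroxymethyl)-3-methylcyclohexan-1-one | O=C1CCC[C@@](C)(CO)C1 | intermediate
8 | [(1R)-1-methyl-3-oxocyclohexyl]methyl 1H-imidazole-1-carboxylate | O=C1CCC[C@@](C)(COC(=O)n2ccnc2)C1 | intermediate
9 | (3aR,7aR)-3a-methylhexahydro-2-benzofuran-1,7-dione | O=C1CCC[C@@]2(C)COC(=O)[C@@H]12 | intermediate
10 | (3aR,7aS)-3a-methyl-7-methylidenehexahydro-2-benzofuran-1(3H)-one | C=C1CCC[C@@]2(C)COC(=O)[C@@H]12 | intermediate
11 | C10,C20-epoxide of 10 (spiro-oxirane, C10 epimers) | O1CC12CCC[C@@]3(C)COC(=O)[C@@H]23 | intermediate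
12 | 2,2,2-trifluoroethyl acrylate | C=CC(=O)OCC(F)(F)F | starting material
13 | C20 alcohol with C9–C8–C7 trifluoroethyl ester arm on C10 | OC[C@@]1(CCC(=O)OCC(F)(F)F)CCC[C@@]2(C)COC(=O)[C@H]21 | intermediate
14 | spiro bis-lactone (6,19-γ-lactone cis-fused to ring A; 7,20-δ-lactone spiro at C10; C9 trans to C6) | O=C1CC[C@@]2(CCC[C@@]3(C)COC(=O)[C@H]32)CO1 | intermediate
15 | allyloxy-tert-butyldimethylsilane | C=CCO[Si](C)(C)C(C)(C)C | starting material
16 | (E)-crotonaldehyde | C/C=C/C=O | starting material
17 | (E)-4-(tert-butyldimethylsilyloxy)but-2-enal | O=C/C=C/CO[Si](C)(C)C(C)(C)C | intermediate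
18 | (triisopropylsilyl)acetylene | C#C[Si](C(C)C)(C(C)C)C(C)C | starting material
19 | (S)-3-[(tert-butyldimethylsilyloxy)methyl]-5-(triisopropylsilyl)pent-4-ynal | CC(C)[Si](C(C)C)(C(C)C)C#C[C@@H](CO[Si](C)(C)C(C)(C)C)CC=O | intermediate
20 | (S)-tert-butyl{[2-(2,2-dimethoxyethyl)-4-(triisopropylsilyl)but-3-yn-1-yl]oxy}dimethylsilane | CC(C)[Si](C(C)C)(C(C)C)C#C[C@@H](CO[Si](C)(C)C(C)(C)C)CC(OC)OC | intermediate
21 | (S)-2-(2,2-dimethoxyethyl)-4-(triisopropylsilyl)but-3-yn-1-ol | CC(C)[Si](C(C)C)(C(C)C)C#C[C@@H](CO)CC(OC)OC | intermediate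
22 | (S)-[3-(iodomethyl)-5,5-dimethoxypent-1-yn-1-yl]tri(propan-2-yl)silane | CC(C)[Si](C(C)C)(C(C)C)C#C[C@@H](CI)CC(OC)OC | intermediate
23 | C8-alkylated spiro bis-lactone (C8 epimers) | O=C1C(C[C@H](C#C[Si](C(C)C)(C(C)C)C(C)C)CC(OC)OC)C[C@@]2(CCC[C@@]3(C)COC(=O)[C@H]32)CO1 | intermediate
24 | C8 phenylselenide of 23 | O=C1C([Se]c4ccccc4)(C[C@H](C#C[Si](C(C)C)(C(C)C)C(C)C)CC(OC)OC)C[C@@]2(CCC[C@@]3(C)COC(=O)[C@H]32)CO1 | intermediate
25 | C8=C9 unsaturated δ-lactone, C11 dimethyl acetal | O=C1C(C[C@H](C#C[Si](C(C)C)(C(C)C)C(C)C)CC(OC)OC)=C[C@@]2(CCC[C@@]3(C)COC(=O)[C@H]32)CO1 | intermediate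
26 | C8=C9 unsaturated δ-lactone, C11 aldehyde | O=C1C(C[C@H](C#C[Si](C(C)C)(C(C)C)C(C)C)CC=O)=C[C@@]2(CCC[C@@]3(C)COC(=O)[C@H]32)CO1 | intermediate
27 | tricyclic C11 alcohol (C11 and C8 epimers) | CC(C)[Si](C(C)C)(C(C)C)C#C[C@@H]2CC(O)[C@H]3[C@@]4(CCC[C@@]5(C)COC(=O)[C@H]54)COC(=O)C3C2 | intermediate
28 | tricyclic C11 ketone (C8 epimers) | CC(C)[Si](C(C)C)(C(C)C)C#C[C@@H]2CC(=O)[C@H]3[C@@]4(CCC[C@@]5(C)COC(=O)[C@H]54)COC(=O)C3C2 | intermediate
29 | 11R alcohol, hydroxyl cis to C10 (C8 epimers) | CC(C)[Si](C(C)C)(C(C)C)C#C[C@@H]2C[C@@H](O)[C@H]3[C@@]4(CCC[C@@]5(C)COC(=O)[C@H]54)COC(=O)C3C2 | intermediate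
30 | 11-O-TBS ether of 29 (C8 epimers) | CC(C)[Si](C(C)C)(C(C)C)C#C[C@@H]2C[C@@H](O[Si](C)(C)C(C)(C)C)[C@H]3[C@@]4(CCC[C@@]5(C)COC(=O)[C@H]54)COC(=O)C3C2 | intermediate
31 | C8 hydroxymethyl tricycle (15-alcohol, 11-OTBS, silylalkyne) | CC(C)[Si](C(C)C)(C(C)C)C#C[C@@H]2C[C@@H](O[Si](C)(C)C(C)(C)C)[C@H]3[C@@]4(CCC[C@@]5(C)COC(=O)[C@H]54)COC(=O)[C@]3(C2)CO | intermediate
32 | terminal alkyne 15-alcohol (11-OTBS) | C#C[C@@H]2C[C@@H](O[Si](C)(C)C(C)(C)C)[C@H]3[C@@]4(CCC[C@@]5(C)COC(=O)[C@H]54)COC(=O)[C@]3(C2)CO | intermediate
33 | C8 aldehyde with C13 ethynyl group, 11-OTBS | C#C[C@@H]2C[C@@H](O[Si](C)(C)C(C)(C)C)[C@H]3[C@@]4(CCC[C@@]5(C)COC(=O)[C@H]54)COC(=O)[C@]3(C2)C=O | intermediate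
34 | 15-oxo-16-ene tetracycle, 11-OTBS | C=C1[C@@H]2C[C@@H](O[Si](C)(C)C(C)(C)C)[C@H]3[C@@]4(CCC[C@@]5(C)COC(=O)[C@H]54)COC(=O)[C@]3(C2)C1=O | intermediate
35 | guidongnin 11-O-TBS ether | C=C1[C@@H]2C[C@@H](O[Si](C)(C)C(C)(C)C)[C@H]3[C@@]4(CCC[C@@]5(C)COC(=O)[C@H]54)COC(=O)[C@]3(C2)[C@@H]1O | intermediate
36 | guidongnin | C=C1[C@@H]2C[C@@H](O)[C@H]3[C@@]4(CCC[C@@]5(C)COC(=O)[C@H]54)COC(=O)[C@]3(C2)[C@@H]1O | target

**Step count**
Total: 24 steps. Longest linear sequence: 19 steps (steps 1–7 and 13–24); fragment 2 takes 5 steps (8–12).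

**Steps most likely to fail**

Step 22. The acyl rhodium hydride may lose CO (decarbonylation) or the terminal alkyne may oligomerise before the bridged ring closes. Fallback with known chemistry, starting from 33: a nickel-catalysed reductive aldehyde–alkyne cyclisation (Ni(cod)2, PBu3, Et3SiH, THF; oxanickelacycle, then σ-bond metathesis with the silane) should give the 15-O-triethylsilyl 16-methylidene tetracycle F1 as C15 epimers. PPTS in MeOH at 0 °C should remove only the triethylsilyl group to give the 15-alcohol F2, and Dess–Martin oxidation converts F2 into enone 34, where the route is rejoined.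

Step 5. The acidic C5–H (enol form) of the β-keto lactone may quench the methylene reagent, so that methylenation stalls at a metal enolate. Fallback starting from 9: NaH and PhNTf2 should give the enol triflate F3, and Pd(PPh3)4-catalysed Kumada coupling with Me3SiCH2MgCl gives the conjugated allylsilane F4. TBAF/AcOH then removes silicon to a dienolate that is protonated kinetically at C5, giving the deconjugated exo-methylene lactone 10, where the route is rejoined.

Step 7. The tertiary C10 radical may disproportionate to the conjugated allylic alcohol (loss of the activated C5–H) or add to the acrylate with poor facial selectivity. Fallback starting from 11: Meinwald rearrangement (BF3·OEt2, CH2Cl2, −78 °C) should give the C10 carbaldehyde F5. Its pyrrolidine enamine should add to methyl acrylate on the convex face (Stork enamine Michael addition, then aqueous AcOH) to give the quaternary aldehyde ester F6. NaBH4 in MeOH followed by TsOH reduces the aldehyde and closes the δ-lactone to 14, where the route is rejoined.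

**Further compounds**
F1 | step 22 | 15-O-triethylsilyl 16-methylidene tetracycle, 11-OTBS (C15 epimers) | C=C1[C@@H]2C[C@@H](O[Si](C)(C)C(C)(C)C)[C@H]3[C@@]4(CCC[C@@]5(C)COC(=O)[C@H]54)COC(=O)[C@]3(C2)C1O[Si](CC)(CC)CC
F2 | step 22 | 15-alcohol, 11-OTBS (C15 epimers) | C=C1[C@@H]2C[C@@H](O[Si](C)(C)C(C)(C)C)[C@H]3[C@@]4(CCC[C@@]5(C)COC(=O)[C@H]54)COC(=O)[C@]3(C2)C1O
F3 | step 5 | enol triflate of 9 (C5=C10) | FC(F)(F)S(=O)(=O)OC1=C2C(=O)OC[C@]2(C)CCC1
F4 | step 5 | C10 (trimethylsilyl)methyl butenolide-type lactone (C5=C10) | C[Si](C)(C)CC1=C2C(=O)OC[C@]2(C)CCC1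
F5 | step 7 | ring A γ-lactone C10 carbaldehyde (C10 epimers) | O=CC1CCC[C@@]2(C)COC(=O)[C@@H]12
F6 | step 7 | C10 quaternary aldehyde with methyl propanoate arm | O=C[C@@]1(CCC(=O)OC)CCC[C@@]2(C)COC(=O)[C@H]21
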